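## Structural features

The target (14) is a linear array of three aromatic rings with no stereocentre: a 4-hydroxyphenyl ring (ring A) is bonded to C5 of a 1,3-oxazole (ring B), whose C2 is bonded to C2 of a 1H-pyrrole (ring C). Ring B carries chlorine at C4 and ring C carries chlorine at C3, C4 and C5, so every carbon of both azoles is substituted and the only C–H bonds left are the four of ring A. The N–H of the perchlorinated pyrrole is acidic and the ring is still oxidisable, and the free phenol would make ring A the most electrophile-prone site; both are best kept masked while electrophilic halogen or palladium is in use. The real difficulty is to place four chlorine atoms on two different azoles without touching the positions of ring A ortho to oxygen, and to make the hindered C2–C2 bond between rings B and C, which is flanked by the pyrrole nitrogen and by C3–Cl. The key step uses the O1–C5(aryl)=C4 unit of ring B, which is the enol of an aryl ketone whose α-carbon carries an isocyanide. C4–C5 can therefore come from acylation of an isocyanoacetate carbanion by the aroyl chloride of ring A, and O1–C2 from addition of the enolate oxygen to the isocyanide carbon. The ester left on C4 sits on the nucleophilic β-carbon of the O1–C5=C4 enol ether and marks exactly the carbon that must end up bearing chlorine.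

## Logic of the disconnections

**14 to 12.** The aryl O–CH3 bond and the pyrrole N–CH2 bond are cut; both are protecting-group bonds. The phenol and the acidic N–H stay masked through every halogenation and the palladium step, and one boron Lewis acid should remove both groups in a single operation by way of the N-hydroxymethyl compound 13. The forward step must leave four C–Cl bonds and the oxazole untouched, and 13 must release formaldehyde on mild basic work-up.

**12 to 6 and 11.** The bond between C2 of ring B and C2 of ring C is cut. C2–H is the only C–H bond on the azole of 6 and the most acidic one, so a C–H arylation needs no prior metalation. All four chlorines are already in place in the two halves, so no halogenation follows the union. The gain is convergence: halves of three and four steps. The forward step must insert palladium into the C–Br bond of 11 in preference to any C–Cl bond, tolerate two ortho substituents, and keep the nitrogen protecting group through carbonate at 110 °C. For that reason an alkoxymethyl group is chosen on nitrogen, not a carbamate, which an electron-poor pyrrole would shed under hot base.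

**6 to 5 to 4.** The C4–Cl bond is traced back to a C4–CO2H bond and then to the methyl ester. The carboxyl carbon is put on C4 by the ring synthesis itself, so ipso-replacement fixes the chlorine site without relying on relative ring reactivity. The exchange is placed before the coupling so that hydroxide and electrophilic chlorine never meet ring C, and so that the least tested reaction runs at the third step on cheap material. The forward step demands that ipso attack at C4 beats chlorination of ring A ortho to the methoxy group.

**4 to 1 and 2.** C4–C5 and O1–C2 are cut, which opens ring B to two commercial compounds. This removes one ring and two skeletal bonds in one operation and fixes aryl at C5 and carboxyl at C4 by connectivity. The forward step needs C-acylation of the isocyanoacetate anion and ring closure of the transient 3.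

**11 to 10, 9, 8 and 7.** The C2–Br bond is traced to a C2–CO2H bond (ipso-bromodecarboxylation), the acid to its ester, the N–CH2 bond to N–H, and the three C–Cl bonds to C–H. The ester carbon marks the future coupling carbon and blocks it during exhaustive chlorination. The ester is used instead of the free acid because a free carboxyl on C2 would be expelled as CO2 by ipso-chlorination. The forward steps demand complete chlorination at the deactivated C3 and ipso attack of bromine on a ring that carries three chlorines.

## Other disconnections considered

**Alternative 1:** Ring B is cut at N3–C2 and O1–C5 and traced to the 4-aryl NH-triazole A1 and the acid chloride A2.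
- Forward step: A1 would be N-acylated by A2. On heating, the N-acyl triazole would open to a diazo imine, lose N2 and close through the acyl oxygen to the 4-unsubstituted oxazole A3. A3 would then need chlorination at C4 and removal of the sulfonate.
- In its favour: ring C enters pre-chlorinated at the acid oxidation level (A2 would come from 8 by hydrolysis and acid chloride formation). The bromodecarboxylation of step 7, the nitrogen protecting group and palladium are all unnecessary, and the aryl group is placed at C5 by the mechanism. On these points the alternative is the better plan.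
- Against it: the C4 chlorine would be introduced last, by electrophilic substitution on a molecule with a free acidic pyrrole N–H, with risk of N-chlorination or ipso attack on ring C. A2 with a free N–H can acylate itself. The denitrogenation needs high temperature and passes through a carbene-like species, and A1 requires an azide cycloaddition.
- Comparison: C4 would be the only unsubstituted azole carbon of A3 and the sulfonate deactivates ring A, so the regiochemical risk of that chlorination is moderate, not severe. Both plans fix the oxazole substitution pattern by the ring synthesis; the chosen plan also fixes the chlorine site through a carbon placeholder. Step counts are about equal (eight to nine operations).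

**Alternative 2:** Ring B is cut at N3–C4 and O1–C5, leading to the N-protected carboxamide A4 and the α-bromo arylacetyl chloride A5.
- Forward step: N-acylation of A4 by A5 and displacement of the benzylic bromide by the imide oxygen would give the racemic oxazol-4(5H)-one A6. A deoxychlorinating agent would then convert the C4 carbonyl into C4–Cl with aromatisation (the C5 stereocentre disappears), and both protecting groups would be removed.
- In its favour: the C4 chlorine is again delivered site-specifically through a placeholder, here oxygen. Deoxychlorination of an enolisable imide carbonyl is better established than the carboxyl-to-chlorine exchange of step 3, so on the least certain step this alternative is the better. Ring C enters pre-chlorinated and no palladium is used.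
- Against it: the nitrogen of A4 is a poor nucleophile (electron-poor, flanked by N–CH2 and C3–Cl), so O-acylation or dehydration of the amide to a nitrile may outrun N-acylation. A6 is an acyl imidate sensitive to hydrolysis. Hot acidic deoxychlorination endangers the N,O-acetal protecting group, and the sulfonate and the nitrogen protecting group need different cleavage conditions.
- Comparison: the annulation is a polar ring closure of reliability comparable to the isocyanide closure. The plan is about one to two steps longer, because A4 and A5 are made separately and two deprotections are needed.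

**Alternative 3:** Ring C is cut at C3–C4 and N1–C5 and traced to the oxazol-2-yl methyl ketoxime A7 and acetylene A8.
- Forward step: in a hydroxide/sulfoxide superbase medium A7 would be O-vinylated, and the O-vinyl oxime would undergo a [3,3] shift and cyclocondensation (Trofimov reaction) to the unsubstituted pyrrolyl oxazole A9. A9 would then need three chlorinations on ring C and O-demethylation.
- In its favour: ring C is made from a two-carbon feedstock with no pyrrole building block, no nitrogen protecting group and no palladium. A7 would be reachable from 6, so the oxazole chemistry is shared. In atom economy for ring C it is the better plan.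
- Against it: hot hydroxide in a dipolar solvent threatens the 4-chlorooxazole (ring opening, substitution of chloride), and N-vinylation of A9 is a usual side reaction. A8 under pressure with strong base is the most hazardous operation of any plan here. Most important, three chlorines would be introduced after the rings are joined, the last at the hindered C3, in competition with the positions of ring A ortho to the methoxy group.
- Comparison: this brings back the undirected chlorination that the chosen plan avoids by carrying all three pyrrole chlorines in 11. The step count would be similar (about nine), since the steps saved on ring C are spent on making A7 from 6 and on the chlorinations.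

Key step: step 1

Assumption (chemistry): the commercial methyl ester 7 is taken as the pyrrole starting material in place of pyrrole-2-carboxylic acid, because a free 2-carboxyl group would be lost by ipso-chlorination during exhaustive ring chlorination.

## Route

Step 1
Reactants: 1 methyl isocyanoacetate; 2 4-methoxybenzoyl chloride
Product: 4 methyl 5-(4-methoxyphenyl)-1,3-oxazole-4-carboxylate, via methyl 2-isocyano-3-(4-methoxyphenyl)-3-oxopropanoate 3 (not isolated)
Conditions: Et3N (2.5 equiv), DMAP (0.1 equiv), THF, 0 °C to rt
Reagents that add atoms: none
Why: This is a Schöllkopf oxazole synthesis. Et3N reversibly deprotonates the CH2 of 1, which is acidified by both the ester and the isocyanide, and the carbanion attacks 2 (or its acyl-DMAP salt) at carbon to form C4–C5 and give 3. Intermediate 3 is more acidic than 1 and is converted by the second equivalent of base into its enolate. The enolate oxygen then adds to the terminal isocyanide carbon (O1–C2) in a 5-endo-dig closure, equivalent to a 1,5-electrocyclisation of the isocyano enolate, and protonation of the resulting C2 anion gives the aromatic ring. No stereocentre is formed. The step needs C-acylation of the anion and not reaction at the isocyanide carbon; the doubly stabilised carbanion is the only strongly nucleophilic site and the isocyanide carbon cannot compete with it for an acyl chloride. Regiochemistry is fixed by connectivity: the aroyl carbon can only become C5 and the ester-bearing carbon C4.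

Step 2
Reactants: 4 methyl 5-(4-methoxyphenyl)-1,3-oxazole-4-carboxylate
Product: 5 5-(4-methoxyphenyl)-1,3-oxazole-4-carboxylic acid
Conditions: LiOH·H2O (1.5 equiv), THF–MeOH–H2O, rt; then 1 M HCl to pH 2
Reagents that add atoms: lithium hydroxide, [Li+].[OH-]
Why: Ester saponification by acyl-oxygen cleavage; the 5-aryloxazole ring and the aryl methyl ether should tolerate aqueous LiOH at room temperature, and no other hydrolysable group is present.

Step 3
Reactants: 5 5-(4-methoxyphenyl)-1,3-oxazole-4-carboxylic acid
Product: 6 4-chloro-5-(4-methoxyphenyl)-1,3-oxazole
Conditions: NCS (1.2 equiv), LiOAc (0.2 equiv), MeCN–H2O (9:1), rt to 50 °C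
Reagents that add atoms: N-chlorosuccinimide, O=C1CCC(=O)N1Cl
Why: Proposed new method: the C4=C5 bond of 5 is an embedded 4-methoxycinnamic acid whose β-carbon C5 is also donated to by O1, so electrophilic chlorine from NCS should add ipso at the carboxylate-bearing C4, the cation at C5 being stabilised by O1 and the anisyl ring, and loss of CO2 then restores the oxazole with chlorine at C4; the closest known reaction type is the LiOAc-catalysed N-halosuccinimide halodecarboxylation of cinnamic acids and of electron-rich heteroaryl carboxylic acids (Hunsdiecker-type ipso substitution).

Step 4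
Reactants: 7 methyl 1H-pyrrole-2-carboxylate
Product: 8 methyl 3,4,5-trichloro-1H-pyrrole-2-carboxylate
Conditions: SO2Cl2 (3.5 equiv), AcOH–CH2Cl2, 0 °C to 40 °C
Reagents that add atoms: sulfuryl chloride, O=S(=O)(Cl)Cl
Why: Exhaustive electrophilic aromatic chlorination; C5 and C4 should react first and the ester-flanked C3 last, hence the excess reagent and gentle warming, while the ester blocks C2 and cannot be expelled by ipso attack.

Step 5
Reactants: 8 methyl 3,4,5-trichloro-1H-pyrrole-2-carboxylate
Product: 9 methyl 3,4,5-trichloro-1-{[2-(trimethylsilyl)ethoxy]methyl}-1H-pyrrole-2-carboxylate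
Conditions: NaH (1.2 equiv), DMF, 0 °C; then SEMCl (1.2 equiv), 0 °C to rt
Reagents that add atoms: 2-(trimethylsilyl)ethoxymethyl chloride, C[Si](C)(C)CCOCCl
Why: N-alkylation (SN2) of the sodium salt of an acidic pyrrole by a chloromethyl ether; the group removes the N–H that would give an unreactive pyrrolide under carbonate in step 8 and should be stable to hydroxide, N-bromosuccinimide and hot carbonate.

Step 6
Reactants: 9 methyl 3,4,5-trichloro-1-{[2-(trimethylsilyl)ethoxy]methyl}-1H-pyrrole-2-carboxylate
Product: 10 3,4,5-trichloro-1-{[2-(trimethylsilyl)ethoxy]methyl}-1H-pyrrole-2-carboxylic acid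
Conditions: LiOH·H2O (3 equiv), THF–MeOH–H2O, 50 °C; then 1 M HCl, 0 °C, to pH 3
Reagents that add atoms: lithium hydroxide, [Li+].[OH-]
Why: Ester saponification; with nitrogen alkylated no pyrrolide can form to retard hydroxide addition, mild warming answers the hindrance from N–CH2 and C3–Cl, and brief cold dilute acid should spare the N,O-acetal.

Step 7
Reactants: 10 3,4,5-trichloro-1-{[2-(trimethylsilyl)ethoxy]methyl}-1H-pyrrole-2-carboxylic acid
Product: 11 2-bromo-3,4,5-trichloro-1-{[2-(trimethylsilyl)ethoxy]methyl}-1H-pyrrole
Conditions: NBS (1.05 equiv), LiOAc (0.2 equiv), MeCN–H2O, 0 °C to rt, dark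
Reagents that add atoms: N-bromosuccinimide, O=C1CCC(=O)N1Br
Why: Hunsdiecker-type ipso-bromodecarboxylation, a known reaction of pyrrole-2-carboxylic acids: electrophilic bromine attacks the carboxylate-bearing α-carbon and CO2 is lost; all other ring positions are blocked, so one equivalent of reagent has a single site to attack.

Step 8
Reactants: 6 4-chloro-5-(4-methoxyphenyl)-1,3-oxazole (1.2 equiv); 11 2-bromo-3,4,5-trichloro-1-{[2-(trimethylsilyl)ethoxy]methyl}-1H-pyrrole
Product: 12 4-chloro-5-(4-methoxyphenyl)-2-(3,4,5-trichloro-1-{[2-(trimethylsilyl)ethoxy]methyl}-1H-pyrrol-2-yl)-1,3-oxazole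
Conditions: Pd(OAc)2 (5 mol %), PPh3 (10 mol %), PivOH (0.3 equiv), Cs2CO3 (2 equiv), toluene, 110 °C, argon
Reagents that add atoms: none
Why: Palladium-catalysed direct C–H arylation of an azole by concerted metalation–deprotonation with pivalate/carbonate; C2–H is the only C–H of the oxazole and its most acidic position, and zerovalent palladium with a triarylphosphine should insert into the C–Br bond well before any of the four C–Cl bonds.

Step 9
Reactants: 12 4-chloro-5-(4-methoxyphenyl)-2-(3,4,5-trichloro-1-{[2-(trimethylsilyl)ethoxy]methyl}-1H-pyrrol-2-yl)-1,3-oxazole
Product: 14 4-[4-chloro-2-(3,4,5-trichloro-1H-pyrrol-2-yl)-1,3-oxazol-5-yl]phenol, via N-hydroxymethyl phenol 13 (not isolated)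
Conditions: BBr3 (6 equiv), CH2Cl2, −78 °C to rt; H2O quench; then K2CO3, THF–H2O, rt; acidify to pH 5
Reagents that add atoms: none
Why: Lewis-acid ether cleavage: BBr3 should demethylate the aryl methyl ether and fragment the N,O-acetal with loss of ethene and Me3SiBr; aqueous quench leaves 13, whose hemiaminal releases formaldehyde under mild base because the trichloropyrrolide is a good leaving group, and the C–Cl bonds and the oxazole are inert to BBr3. An aqueous quench is used instead of a methanolic one so that no N-methoxymethyl compound can form.

## Compound list

1 | methyl isocyanoacetate | COC(=O)C[N+]#[C-] | starting material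
2 | 4-methoxybenzoyl chloride | COc1ccc(C(Cl)=O)cc1 | starting material
3 | methyl 2-isocyano-3-(4-methoxyphenyl)-3-oxopropanoate (racemic, enolisable, not isolated) | COC(=O)C([N+]#[C-])C(=O)c1ccc(OC)cc1 | intermediate
4 | methyl 5-(4-methoxyphenyl)-1,3-oxazole-4-carboxylate | COC(=O)c1ncoc1-c1ccc(OC)cc1 | intermediate
5 | 5-(4-methoxyphenyl)-1,3-oxazole-4-carboxylic acid | COc1ccc(-c2ocnc2C(=O)O)cc1 | intermediate
6 | 4-chloro-5-(4-methoxyphenyl)-1,3-oxazole | COc1ccc(-c2ocnc2Cl)cc1 | intermediate
7 | methyl 1H-pyrrole-2-carboxylate | COC(=O)c1ccc[nH]1 | starting material
8 | methyl 3,4,5-trichloro-1H-pyrrole-2-carboxylate | COC(=O)c1[nH]c(Cl)c(Cl)c1Cl | intermediate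
9 | methyl 3,4,5-trichloro-1-{[2-(trimethylsilyl)ethoxy]methyl}-1H-pyrrole-2-carboxylate | COC(=O)c1c(Cl)c(Cl)c(Cl)n1COCC[Si](C)(C)C | intermediate
10 | 3,4,5-trichloro-1-{[2-(trimethylsilyl)ethoxy]methyl}-1H-pyrrole-2-carboxylic acid | OC(=O)c1c(Cl)c(Cl)c(Cl)n1COCC[Si](C)(C)C | intermediate
11 | 2-bromo-3,4,5-trichloro-1-{[2-(trimethylsilyl)ethoxy]methyl}-1H-pyrrole | Brc1c(Cl)c(Cl)c(Cl)n1COCC[Si](C)(C)C | intermediate
12 | 4-chloro-5-(4-methoxyphenyl)-2-(3,4,5-trichloro-1-{[2-(trimethylsilyl)ethoxy]methyl}-1H-pyrrol-2-yl)-1,3-oxazole | COc1ccc(-c2oc(-c3c(Cl)c(Cl)c(Cl)n3COCC[Si](C)(C)C)nc2Cl)cc1 | intermediate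
13 | 4-{4-chloro-2-[3,4,5-trichloro-1-(hydroxymethyl)-1H-pyrrol-2-yl]-1,3-oxazol-5-yl}phenol (not isolated) | OCn1c(Cl)c(Cl)c(Cl)c1-c1nc(Cl)c(-c2ccc(O)cc2)o1 | intermediate
14 | 4-[4-chloro-2-(3,4,5-trichloro-1H-pyrrol-2-yl)-1,3-oxazol-5-yl]phenol | Oc1ccc(-c2oc(-c3[nH]c(Cl)c(Cl)c3Cl)nc2Cl)cc1 | target

## Step count and least certain steps

Total step count: 9. Longest linear sequence: 6 steps (7 to 14 through steps 4, 5, 6, 7, 8 and 9); the oxazole branch contributes 5 steps (steps 1, 2, 3, 8 and 9).

**Step 3 (carries the label "Proposed new method:").** The most likely failure is sluggish ipso attack at C4, because the carboxyl group deactivates the oxazole until it is ionised. Chlorination of ring A ortho to the methoxy group or chlorination without loss of CO2 could then take over. Fallback with known chemistry, from 5: copper-catalysed protodecarboxylation (Cu2O, 1,10-phenanthroline, NMP–quinoline, 170 °C) should give 5-(4-methoxyphenyl)-1,3-oxazole F1. Electrophilic chlorination of F1 with NCS in DMF at C4, the enol-ether β-carbon at which 5-aryloxazoles are halogenated, returns to the route at 6.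

**Step 1 (key step).** The electron-rich aroyl chloride is a moderate electrophile, so C-acylation may be slow. Base-induced self-condensation of the isocyanoacetate or hydrolysis of the acyl chloride could then consume the partners before ring closure. Fallback, a Robinson–Gabriel closure in place of the isocyanide closure, from 2: C-acylation of the benzophenone imine of methyl glycinate (KOtBu, THF, −78 °C) should give methyl 2-[(diphenylmethylidene)amino]-3-(4-methoxyphenyl)-3-oxopropanoate F2. Aqueous HCl in THF hydrolyses the imine to methyl 2-amino-3-(4-methoxyphenyl)-3-oxopropanoate hydrochloride F3. N-Formylation with acetic formic anhydride, with slow addition of Et3N, gives methyl 2-formamido-3-(4-methoxyphenyl)-3-oxopropanoate F4. Cyclodehydration (PPh3, I2, Et3N, CH2Cl2) closes the oxazole and returns to the route at 4.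

**Step 8.** Oxidative addition and C–H metalation at a C–Br bond flanked by N–CH2 and C3–Cl may be slow. Protodebromination, homocoupling or insertion into a C–Cl bond could then compete. Fallback, a stoichiometric organozinc coupling in place of C–H activation, from 6: C2 zincation with TMPZnCl·LiCl (THF, 25 °C) should give [4-chloro-5-(4-methoxyphenyl)-1,3-oxazol-2-yl]zinc chloride F5. Negishi coupling of F5 with 11 (Pd(PPh3)4, THF, 50 °C) returns to the route at 12.

**Step 9.** Removal of the nitrogen protecting group may stop halfway, with retention of an N–CH2 fragment, or the liberated formaldehyde may re-alkylate the phenol ring during work-up. Fallback, a two-stage orthogonal deprotection, from 12: fluoride cleavage (Bu4NF, ethylenediamine, THF, 60 °C) should give 4-chloro-5-(4-methoxyphenyl)-2-(3,4,5-trichloro-1H-pyrrol-2-yl)-1,3-oxazole F6. Demethylation of F6 alone with BBr3 in CH2Cl2 returns to the route at 14.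

**Step 7.** Three chlorines lower the nucleophilicity of the pyrrole, so ipso attack of bromine may be slow and oxidative degradation may intervene. Fallback, from 10: protodecarboxylation (Ag2CO3 cat., AcOH, DMSO, 120 °C) should give 2,3,4-trichloro-1-{[2-(trimethylsilyl)ethoxy]methyl}-1H-pyrrole F7. Bromination of F7 with NBS in THF at −78 to 0 °C at its only free position, the α-carbon, returns to the route at 11.

## Further compounds

F1 | step 3 | 5-(4-methoxyphenyl)-1,3-oxazole | COc1ccc(-c2cnco2)cc1
F2 | step 1 | methyl 2-[(diphenylmethylidene)amino]-3-(4-methoxyphenyl)-3-oxopropanoate (racemic) | COC(=O)C(N=C(c1ccccc1)c1ccccc1)C(=O)c1ccc(OC)cc1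
F3 | step 1 | methyl 2-amino-3-(4-methoxyphenyl)-3-oxopropanoate hydrochloride (racemic) | COC(=O)C(N)C(=O)c1ccc(OC)cc1.Cl
F4 | step 1 | methyl 2-formamido-3-(4-methoxyphenyl)-3-oxopropanoate (racemic) | COC(=O)C(NC=O)C(=O)c1ccc(OC)cc1
F5 | step 8 | [4-chloro-5-(4-methoxyphenyl)-1,3-oxazol-2-yl]zinc chloride | COc1ccc(-c2oc([Zn]Cl)nc2Cl)cc1
F6 | step 9 | 4-chloro-5-(4-methoxyphenyl)-2-(3,4,5-trichloro-1H-pyrrol-2-yl)-1,3-oxazole | COc1ccc(-c2oc(-c3[nH]c(Cl)c(Cl)c3Cl)nc2Cl)cc1
F7 | step 7 | 2,3,4-trichloro-1-{[2-(trimethylsilyl)ethoxy]methyl}-1H-pyrrole | Clc1cn(COCC[Si](C)(C)C)c(Cl)c1Cl
A1 | alternative 1 | 4-(1H-1,2,3-triazol-4-yl)phenyl 4-methylbenzenesulfonate | Cc1ccc(S(=O)(=O)Oc2ccc(-c3c[nH]nn3)cc2)cc1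
A2 | alternative 1 | 3,4,5-trichloro-1H-pyrrole-2-carbonyl chloride | O=C(Cl)c1[nH]c(Cl)c(Cl)c1Cl
A3 | alternative 1 | 4-[2-(3,4,5-trichloro-1H-pyrrol-2-yl)-1,3-oxazol-5-yl]phenyl 4-methylbenzenesulfonate | Cc1ccc(S(=O)(=O)Oc2ccc(-c3cnc(-c4[nH]c(Cl)c(Cl)c4Cl)o3)cc2)cc1
A4 | alternative 2 | 3,4,5-trichloro-1-{[2-(trimethylsilyl)ethoxy]methyl}-1H-pyrrole-2-carboxamide | NC(=O)c1c(Cl)c(Cl)c(Cl)n1COCC[Si](C)(C)C
A5 | alternative 2 | racemic 4-(1-bromo-2-chloro-2-oxoethyl)phenyl 4-methylbenzenesulfonate | Cc1ccc(S(=O)(=O)Oc2ccc(C(Br)C(Cl)=O)cc2)cc1
A6 | alternative 2 | racemic 4-[4-oxo-2-(3,4,5-trichloro-1-{[2-(trimethylsilyl)ethoxy]methyl}-1H-pyrrol-2-yl)-4,5-dihydro-1,3-oxazol-5-yl]phenyl 4-methylbenzenesulfonate | O=C1N=C(c2c(Cl)c(Cl)c(Cl)n2COCC[Si](C)(C)C)OC1c1ccc(OS(=O)(=O)c2ccc(C)cc2)cc1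
A7 | alternative 3 | 1-[4-chloro-5-(4-methoxyphenyl)-1,3-oxazol-2-yl]ethan-1-one oxime | COc1ccc(-c2oc(C(C)=NO)nc2Cl)cc1
A8 | alternative 3 | acetylene | C#C
A9 | alternative 3 | 4-chloro-5-(4-methoxyphenyl)-2-(1H-pyrrol-2-yl)-1,3-oxazole | COc1ccc(-c2oc(-c3ccc[nH]3)nc2Cl)cc1
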